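**Plan**

- Retrosynthetic cuts: (a) the C(=O)–heptyl bond of the ring B ketone (thiol ester plus heptylzinc); (b) in one operation, the ring B C1–carboxyl and C6–CH2 bonds (aryne plus malonate); (c) the O–acyl bond between the ring A C4 oxygen and a malonyl unit; (d) the benzylic CH2–C(=O) bond of the ring A side chain (toluate anion plus Weinreb amide).
- Enabling feature: in ring B the depside carboxyl carbon on C1 sits between the C2 oxygen and the C6 benzylic CH2. This vicinal acyl/alkyl pair next to an oxygen is what a 3-benzyloxybenzyne leaves when it inserts into the CH2–C(=O) bond of a malonate.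
- Forward order: methyl orsellinate is turned into the ring A phenol with its ketone masked as a dioxolane and then into an aryl tert-butyl malonate; 3,5-bis(benzyloxy)phenol is turned into a silyl aryl triflate.
- The aryne insertion joins the two halves and creates the hindered depside ester by acyl migration; the tert-butyl ester is then converted via acid and thiol ester into the heptyl ketone, and three benzyl ethers are removed.
- No ring is formed (both benzene rings are bought) and the target has no stereocentre, so no stereocontrol is needed.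

Key step: step 11

Remark: ring A is numbered from its methoxycarbonyl-bearing carbon (C1) and ring B from the carbon bearing the depside carboxyl (C1); 3,5-bis(benzyloxy)phenol and mono-tert-butyl malonate are taken as purchasable.

**Route**

Step 1
Reactants: 1 octanoyl chloride
Product: 2 N-methoxy-N-methyloctanamide
Conditions: MeNHOMe·HCl, K2CO3, CH2Cl2/H2O, 0 °C to rt
Reagents that add atoms: N,O-dimethylhydroxylamine hydrochloride, Cl.CNOC
Why: Schotten–Baumann N-acylation of the hydroxylamine by the acid chloride, with the biphasic carbonate base taking up both equivalents of HCl.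

Step 2
Reactants: 3 methyl orsellinate (methyl 2,4-dihydroxy-6-methylbenzoate)
Product: 4 methyl 4-(allyloxy)-2-hydroxy-6-methylbenzoate
Conditions: allyl bromide (1.05 equiv), K2CO3 (1.1 equiv), acetone, reflux
Reagents that add atoms: allyl bromide, C=CCBr
Why: Williamson etherification should be selective for the 4-hydroxyl, because the 2-hydroxyl is held in a hydrogen bond to the ester carbonyl and is the less acidic and less nucleophilic phenol.

Step 3
Reactants: 4 methyl 4-(allyloxy)-2-hydroxy-6-methylbenzoate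
Product: 5 methyl 4-(allyloxy)-2-(benzyloxy)-6-methylbenzoate
Conditions: BnBr, K2CO3, DMF, 60 °C
Reagents that add atoms: benzyl bromide, BrCc1ccccc1
Why: Williamson benzylation of the remaining hydrogen-bonded phenol under more forcing conditions, to which the allyl ether and methyl ester are inert.

Step 4
Reactants: 5 methyl 4-(allyloxy)-2-(benzyloxy)-6-methylbenzoate; 2 N-methoxy-N-methyloctanamide
Product: 7 methyl 4-(allyloxy)-2-(benzyloxy)-6-(2-oxononyl)benzoate, via benzylic organolithium 6 (not isolated)
Conditions: LiN(iPr)2 (2.2 equiv), THF, −78 °C; then 2, −78 °C; AcOH quench at −78 °C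
Reagents that add atoms: none
Why: Lateral lithiation of an ortho-toluate ester followed by acylation with a Weinreb amide, where the chelated tetrahedral adduct and enolisation of the product by the second equivalent of base prevent over-addition.

Step 5
Reactants: 7 methyl 4-(allyloxy)-2-(benzyloxy)-6-(2-oxononyl)benzoate
Product: 8 methyl 4-(allyloxy)-2-(benzyloxy)-6-[(2-heptyl-1,3-dioxolan-2-yl)methyl]benzoate
Conditions: TMSOCH2CH2OTMS, TMSOTf (10 mol %), CH2Cl2, −78 to −20 °C; pyridine quench
Reagents that add atoms: 1,2-bis(trimethylsilyloxy)ethane, C[Si](C)(C)OCCO[Si](C)(C)C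
Why: Noyori ketalisation under aprotic low-temperature conditions, chosen because hot protic acid would favour enol lactonisation of the keto ester to an isocoumarin.

Step 6
Reactants: 8 methyl 4-(allyloxy)-2-(benzyloxy)-6-[(2-heptyl-1,3-dioxolan-2-yl)methyl]benzoate
Product: 9 methyl 2-(benzyloxy)-6-[(2-heptyl-1,3-dioxolan-2-yl)methyl]-4-hydroxybenzoate
Conditions: Pd(PPh3)4 (5 mol %), morpholine, THF, rt
Reagents that add atoms: none
Why: Tsuji–Trost deallylation, in which zerovalent palladium ionises the aryl allyl ether and morpholine traps the allyl fragment under basic conditions that spare the ketal, benzyl ether and ester.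

Step 7
Reactants: 9 methyl 2-(benzyloxy)-6-[(2-heptyl-1,3-dioxolan-2-yl)methyl]-4-hydroxybenzoate; 10 mono-tert-butyl malonate
Product: 11 3-(benzyloxy)-5-[(2-heptyl-1,3-dioxolan-2-yl)methyl]-4-(methoxycarbonyl)phenyl tert-butyl malonate
Conditions: DCC, DMAP (10 mol %), CH2Cl2, 0 °C to rt
Reagents that add atoms: none
Why: Steglich esterification of the phenol with the malonic half ester under neutral carbodiimide conditions that the tert-butyl ester and ketal tolerate.

Step 8
Reactants: 12 3,5-bis(benzyloxy)phenol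
Product: 13 3,5-bis(benzyloxy)phenyl N-isopropylcarbamate
Conditions: iPrNCO, Et3N (20 mol %), CH2Cl2, rt
Reagents that add atoms: isopropyl isocyanate, CC(C)N=C=O
Why: Base-catalysed addition of the phenol to the isocyanate gives the carbamate that will direct metalation and later leave under mild base.

Step 9
Reactants: 13 3,5-bis(benzyloxy)phenyl N-isopropylcarbamate
Product: 17 3,5-bis(benzyloxy)-2-(trimethylsilyl)phenyl N-isopropylcarbamate, via N-silyl carbamate 14 (not isolated), via aryllithium 15 (not isolated), via N-silyl C-silyl carbamate 16 (not isolated)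
Conditions: TBSOTf, TMEDA, Et2O, 0 °C to rt; then n-BuLi, TMEDA, −78 °C; then TMSCl, −78 °C to rt; aq NaHSO4 work-up
Reagents that add atoms: chlorotrimethylsilane, C[Si](C)(C)Cl
Why: Directed ortho-metalation, in which the N-silylated carbamate and the flanking benzyloxy group together direct lithiation to C2 (equivalent to C6), the aryllithium is silylated, and the N-silyl group is lost in the acidic work-up.

Step 10
Reactants: 17 3,5-bis(benzyloxy)-2-(trimethylsilyl)phenyl N-isopropylcarbamate
Product: 19 3,5-bis(benzyloxy)-2-(trimethylsilyl)phenyl trifluoromethanesulfonate, via silylphenol 18 (not isolated)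
Conditions: DBU, Et2NH, MeCN, 40 °C; then PhNTf2, rt
Reagents that add atoms: N-phenylbis(trifluoromethanesulfonimide), O=S(=O)(N(c1ccccc1)S(=O)(=O)C(F)(F)F)C(F)(F)F
Why: Base-promoted elimination of the N-monosubstituted carbamate to the isocyanate (trapped by diethylamine) frees the phenoxide, which is triflated in the same pot by a mild triflyl donor without protodesilylation.

Step 11
Reactants: 11 3-(benzyloxy)-5-[(2-heptyl-1,3-dioxolan-2-yl)methyl]-4-(methoxycarbonyl)phenyl tert-butyl malonate; 19 3,5-bis(benzyloxy)-2-(trimethylsilyl)phenyl trifluoromethanesulfonate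
Product: 21 3-(benzyloxy)-5-[(2-heptyl-1,3-dioxolan-2-yl)methyl]-4-(methoxycarbonyl)phenyl 2,4-bis(benzyloxy)-6-(2-tert-butoxy-2-oxoethyl)benzoate, via 3,5-bis(benzyloxy)benzyne 20 (not isolated)
Conditions: KF (3 equiv), 18-crown-6 (3 equiv), THF, 0 °C to rt; 19 (1.3 equiv) added slowly
Reagents that add atoms: none
Why: Fluoride removes the silyl group of 19 and triflate departs to give aryne 20; the potassium enolate of 11 adds through carbon to the aryne carbon remote from the C3 benzyloxy group, so the aryl anion forms beside that inductively withdrawing oxygen. The aryl anion closes 4-exo-trig onto the neighbouring aryl ester carbonyl to a benzocyclobutenoxide, which opens by C–C cleavage to the tert-butyl ester enolate and is protonated, so the aryl–C(=O) and aryl–CH2 bonds of ring B form together and the four-membered ring does not survive. The closest known reaction type is the fluoride-induced insertion of arynes into the CH2–C(=O) bond of malonic diesters and β-ketoesters (aryne acyl-alkylation). No stereocentre is created. Two selectivities are needed: the site of enolate addition, secured by the benzyloxy group next to the triple bond, and the choice of carbonyl, secured because the aryl ester is more electrophilic and far less hindered than the tert-butyl ester. Room temperature and slow addition of 19 should hold back loss of the ring A phenoxide from the enolate and plain α-arylation.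

Step 12
Reactants: 21 3-(benzyloxy)-5-[(2-heptyl-1,3-dioxolan-2-yl)methyl]-4-(methoxycarbonyl)phenyl 2,4-bis(benzyloxy)-6-(2-tert-butoxy-2-oxoethyl)benzoate
Product: 22 3-(benzyloxy)-4-(methoxycarbonyl)-5-(2-oxononyl)phenyl 2,4-bis(benzyloxy)-6-(carboxymethyl)benzoate
Conditions: TFA/CH2Cl2/H2O (10:10:1), 0 °C to rt; evaporation with toluene, no basic work-up
Reagents that add atoms: water, O
Why: Acidolysis of the tert-butyl ester by alkyl–oxygen cleavage and hydrolysis of the dioxolane proceed together in aqueous trifluoroacetic acid, to which the benzyl ethers, the methyl ester and the hindered aryl ester should be stable at room temperature.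

Step 13
Reactants: 22 3-(benzyloxy)-4-(methoxycarbonyl)-5-(2-oxononyl)phenyl 2,4-bis(benzyloxy)-6-(carboxymethyl)benzoate
Product: 23 3-(benzyloxy)-4-(methoxycarbonyl)-5-(2-oxononyl)phenyl 2,4-bis(benzyloxy)-6-[2-(ethylsulfanyl)-2-oxoethyl]benzoate
Conditions: EtSH, DCC, DMAP (10 mol %), CH2Cl2, 0 °C
Reagents that add atoms: ethanethiol, CCS
Why: Steglich thiol ester formation, in which rapid carbodiimide activation of the arylacetic acid at 0 °C should outpace any attack of the carboxylate on the neighbouring aryl ester.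

Step 14
Reactants: 23 3-(benzyloxy)-4-(methoxycarbonyl)-5-(2-oxononyl)phenyl 2,4-bis(benzyloxy)-6-[2-(ethylsulfanyl)-2-oxoethyl]benzoate; 24 1-bromoheptane
Product: 26 3-(benzyloxy)-4-(methoxycarbonyl)-5-(2-oxononyl)phenyl 2,4-bis(benzyloxy)-6-(2-oxononyl)benzoate, via heptylzinc bromide 25 (not isolated)
Conditions: 24, Zn dust, LiCl, THF, 50 °C; then 23, PdCl2(PPh3)2 (5 mol %), toluene/THF, rt
Reagents that add atoms: none
Why: Fukuyama ketone synthesis, in which zerovalent palladium formed from the divalent palladium precatalyst inserts into the C–S bond and the acylpalladium is alkylated by the mild heptylzinc reagent, which leaves the ketone, both esters and the benzyl ethers untouched.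

Step 15
Reactants: 26 3-(benzyloxy)-4-(methoxycarbonyl)-5-(2-oxononyl)phenyl 2,4-bis(benzyloxy)-6-(2-oxononyl)benzoate
Product: 27 3-hydroxy-4-(methoxycarbonyl)-5-(2-oxononyl)phenyl 2,4-dihydroxy-6-(2-oxononyl)benzoate (CNP0110390.0)
Conditions: H2 (1 atm), Pd/C (10 wt %), EtOAc, rt
Reagents that add atoms: none
Why: Hydrogenolysis of the three aryl benzyl ethers over Pd/C, under which neither the aliphatic ketones nor the methyl and aryl esters should be reduced.

**Compound list**

1 | octanoyl chloride | CCCCCCCC(=O)Cl | starting material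
2 | N-methoxy-N-methyloctanamide | CCCCCCCC(=O)N(C)OC | intermediate
3 | methyl orsellinate (methyl 2,4-dihydroxy-6-methylbenzoate) | COC(=O)c1c(C)cc(O)cc1O | starting material
4 | methyl 4-(allyloxy)-2-hydroxy-6-methylbenzoate | COC(=O)c1c(C)cc(OCC=C)cc1O | intermediate
5 | methyl 4-(allyloxy)-2-(benzyloxy)-6-methylbenzoate | COC(=O)c1c(C)cc(OCC=C)cc1OCc1ccccc1 | intermediate
6 | benzylic organolithium of 5 (lithiomethyl in place of the 6-methyl group) | COC(=O)c1c(C[Li])cc(OCC=C)cc1OCc1ccccc1 | intermediate
7 | methyl 4-(allyloxy)-2-(benzyloxy)-6-(2-oxononyl)benzoate | COC(=O)c1c(CC(=O)CCCCCCC)cc(OCC=C)cc1OCc1ccccc1 | intermediate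
8 | methyl 4-(allyloxy)-2-(benzyloxy)-6-[(2-heptyl-1,3-dioxolan-2-yl)methyl]benzoate | COC(=O)c1c(CC2(CCCCCCC)OCCO2)cc(OCC=C)cc1OCc1ccccc1 | intermediate
9 | methyl 2-(benzyloxy)-6-[(2-heptyl-1,3-dioxolan-2-yl)methyl]-4-hydroxybenzoate | COC(=O)c1c(CC2(CCCCCCC)OCCO2)cc(O)cc1OCc1ccccc1 | intermediate
10 | mono-tert-butyl malonate | CC(C)(C)OC(=O)CC(=O)O | starting material
11 | 3-(benzyloxy)-5-[(2-heptyl-1,3-dioxolan-2-yl)methyl]-4-(methoxycarbonyl)phenyl tert-butyl malonate | CC(C)(C)OC(=O)CC(=O)Oc1cc(OCc2ccccc2)c(C(=O)OC)c(CC2(CCCCCCC)OCCO2)c1 | intermediate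
12 | 3,5-bis(benzyloxy)phenol | Oc1cc(OCc2ccccc2)cc(OCc2ccccc2)c1 | starting material
13 | 3,5-bis(benzyloxy)phenyl N-isopropylcarbamate | CC(C)NC(=O)Oc1cc(OCc2ccccc2)cc(OCc2ccccc2)c1 | intermediate
14 | 3,5-bis(benzyloxy)phenyl N-(tert-butyldimethylsilyl)-N-isopropylcarbamate | CC(C)N(C(=O)Oc1cc(OCc2ccccc2)cc(OCc2ccccc2)c1)[Si](C)(C)C(C)(C)C | intermediate
15 | 2-lithio derivative of 14 (lithium between the carbamate oxygen and a benzyloxy group) | CC(C)N(C(=O)Oc1cc(OCc2ccccc2)cc(OCc2ccccc2)c1[Li])[Si](C)(C)C(C)(C)C | intermediate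
16 | 3,5-bis(benzyloxy)-2-(trimethylsilyl)phenyl N-(tert-butyldimethylsilyl)-N-isopropylcarbamate | CC(C)N(C(=O)Oc1cc(OCc2ccccc2)cc(OCc2ccccc2)c1[Si](C)(C)C)[Si](C)(C)C(C)(C)C | intermediate
17 | 3,5-bis(benzyloxy)-2-(trimethylsilyl)phenyl N-isopropylcarbamate | CC(C)NC(=O)Oc1cc(OCc2ccccc2)cc(OCc2ccccc2)c1[Si](C)(C)C | intermediate
18 | 3,5-bis(benzyloxy)-2-(trimethylsilyl)phenol | C[Si](C)(C)c1c(O)cc(OCc2ccccc2)cc1OCc1ccccc1 | intermediate
19 | 3,5-bis(benzyloxy)-2-(trimethylsilyl)phenyl trifluoromethanesulfonate | C[Si](C)(C)c1c(OS(=O)(=O)C(F)(F)F)cc(OCc2ccccc2)cc1OCc1ccccc1 | intermediate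
20 | 3,5-bis(benzyloxy)benzyne (triple bond C1–C2, benzyloxy groups on C3 and C5) | C1#CC(OCc2ccccc2)=CC(OCc2ccccc2)=C1 | intermediate
21 | 3-(benzyloxy)-5-[(2-heptyl-1,3-dioxolan-2-yl)methyl]-4-(methoxycarbonyl)phenyl 2,4-bis(benzyloxy)-6-(2-tert-butoxy-2-oxoethyl)benzoate | CC(C)(C)OC(=O)Cc1cc(OCc2ccccc2)cc(OCc2ccccc2)c1C(=O)Oc1cc(OCc2ccccc2)c(C(=O)OC)c(CC2(CCCCCCC)OCCO2)c1 | intermediate
22 | 3-(benzyloxy)-4-(methoxycarbonyl)-5-(2-oxononyl)phenyl 2,4-bis(benzyloxy)-6-(carboxymethyl)benzoate | OC(=O)Cc1cc(OCc2ccccc2)cc(OCc2ccccc2)c1C(=O)Oc1cc(OCc2ccccc2)c(C(=O)OC)c(CC(=O)CCCCCCC)c1 | intermediate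
23 | 3-(benzyloxy)-4-(methoxycarbonyl)-5-(2-oxononyl)phenyl 2,4-bis(benzyloxy)-6-[2-(ethylsulfanyl)-2-oxoethyl]benzoate | CCSC(=O)Cc1cc(OCc2ccccc2)cc(OCc2ccccc2)c1C(=O)Oc1cc(OCc2ccccc2)c(C(=O)OC)c(CC(=O)CCCCCCC)c1 | intermediate
24 | 1-bromoheptane | CCCCCCCBr | starting material
25 | heptylzinc bromide (THF solution, LiCl present) | CCCCCCC[Zn]Br | intermediate
26 | 3-(benzyloxy)-4-(methoxycarbonyl)-5-(2-oxononyl)phenyl 2,4-bis(benzyloxy)-6-(2-oxononyl)benzoate | CCCCCCCC(=O)Cc1cc(OCc2ccccc2)cc(OCc2ccccc2)c1C(=O)Oc1cc(OCc2ccccc2)c(C(=O)OC)c(CC(=O)CCCCCCC)c1 | intermediate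
27 | 3-hydroxy-4-(methoxycarbonyl)-5-(2-oxononyl)phenyl 2,4-dihydroxy-6-(2-oxononyl)benzoate (CNP0110390.0) | CCCCCCCC(=O)Cc1cc(OC(=O)c2c(O)cc(O)cc2CC(=O)CCCCCCC)cc(O)c1C(=O)OC | target

**Step count**

Total: 15 steps. Longest linear sequence: 11 steps (3 to 27 through steps 2–7 and 11–15); steps 1 and 8–10 are side branches.

**Steps most likely to fail**

Step 11. The malonate enolate may expel the ring A phenoxide (elimination to a ketene) before it meets the aryne, the aryl anion may be quenched by proton transfer before it closes onto the ester carbonyl (plain α-arylation), or the acyl shift may be slow for so large an aryl ester. The fallback leaves the route at 10 and 19 and returns at 21; it delivers the acyl group from a small ester and makes the depside bond afterwards by ordinary acylation. Alkylation of 10 with allyl bromide (K2CO3, DMF) would give allyl tert-butyl malonate F1. Insertion of aryne 20, generated from 19 with KF/18-crown-6 in THF, into F1 is the established dialkyl malonate case; the aryl anion should choose the unhindered allyl ester and give allyl 2,4-bis(benzyloxy)-6-(2-tert-butoxy-2-oxoethyl)benzoate F2. Pd(PPh3)4 and morpholine would release 2,4-bis(benzyloxy)-6-(2-tert-butoxy-2-oxoethyl)benzoic acid F3, which DCC/DMAP in CH2Cl2 would couple with phenol 9 to give 21.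

Step 5. Under the Lewis acid the activated ketone may be captured by the neighbouring methyl ester (enol lactonisation toward an isocoumarin) or be converted into a silyl enol ether faster than the dioxolane forms. The fallback leaves the route at 7 and returns at 22; it carries the ketone unprotected and relies on the malonate CH2 being several pKa units more acidic than the benzylic ketone. Deallylation of 7 (Pd(PPh3)4, morpholine, THF) would give methyl 2-(benzyloxy)-4-hydroxy-6-(2-oxononyl)benzoate F4. DCC/DMAP coupling with 10 would give 3-(benzyloxy)-4-(methoxycarbonyl)-5-(2-oxononyl)phenyl tert-butyl malonate F5. Insertion of aryne 20 (from 19, KF/18-crown-6, THF, rt) would give 3-(benzyloxy)-4-(methoxycarbonyl)-5-(2-oxononyl)phenyl 2,4-bis(benzyloxy)-6-(2-tert-butoxy-2-oxoethyl)benzoate F6, and TFA in CH2Cl2 would cleave its tert-butyl ester to give 22.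

Step 13. Once the arylacetic acid is ionised by the basic catalyst, the carboxylate may attack the adjacent aryl ester and expel the ring A phenoxide through a six-membered cyclic anhydride, breaking the depside before the thiol ester forms. The fallback leaves the route at 22 and returns at 26; it avoids both base and the thiol ester. Oxalyl chloride with catalytic DMF in CH2Cl2 at 0 °C would convert 22 into 3-(benzyloxy)-4-(methoxycarbonyl)-5-(2-oxononyl)phenyl 2,4-bis(benzyloxy)-6-(2-chloro-2-oxoethyl)benzoate F7. Negishi acylation of F7 with heptylzinc bromide 25 under Pd(PPh3)4 in THF at 0 °C would give 26 directly.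

**Further compounds**

F1 | step 11 | allyl tert-butyl malonate | C=CCOC(=O)CC(=O)OC(C)(C)C
F2 | step 11 | allyl 2,4-bis(benzyloxy)-6-(2-tert-butoxy-2-oxoethyl)benzoate | C=CCOC(=O)c1c(CC(=O)OC(C)(C)C)cc(OCc2ccccc2)cc1OCc1ccccc1
F3 | step 11 | 2,4-bis(benzyloxy)-6-(2-tert-butoxy-2-oxoethyl)benzoic acid | OC(=O)c1c(CC(=O)OC(C)(C)C)cc(OCc2ccccc2)cc1OCc1ccccc1
F4 | step 5 | methyl 2-(benzyloxy)-4-hydroxy-6-(2-oxononyl)benzoate | COC(=O)c1c(CC(=O)CCCCCCC)cc(O)cc1OCc1ccccc1
F5 | step 5 | 3-(benzyloxy)-4-(methoxycarbonyl)-5-(2-oxononyl)phenyl tert-butyl malonate | CC(C)(C)OC(=O)CC(=O)Oc1cc(OCc2ccccc2)c(C(=O)OC)c(CC(=O)CCCCCCC)c1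
F6 | step 5 | 3-(benzyloxy)-4-(methoxycarbonyl)-5-(2-oxononyl)phenyl 2,4-bis(benzyloxy)-6-(2-tert-butoxy-2-oxoethyl)benzoate | CC(C)(C)OC(=O)Cc1cc(OCc2ccccc2)cc(OCc2ccccc2)c1C(=O)Oc1cc(OCc2ccccc2)c(C(=O)OC)c(CC(=O)CCCCCCC)c1
F7 | step 13 | 3-(benzyloxy)-4-(methoxycarbonyl)-5-(2-oxononyl)phenyl 2,4-bis(benzyloxy)-6-(2-chloro-2-oxoethyl)benzoate | ClC(=O)Cc1cc(OCc2ccccc2)cc(OCc2ccccc2)c1C(=O)Oc1cc(OCc2ccccc2)c(C(=O)OC)c(CC(=O)CCCCCCC)c1
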